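**Strategy.** The furan is dissected at its C3–C4 bond: C3 carries only hydrogen and C4 carries the (R)-acyloxy prenyl side chain, so these two carbons can be the termini of two alkenes held together through the ring oxygen. A ruthenium-catalysed ring-closing metathesis of a bis-allylic ether forms that bond and the five-membered ring in one operation. It gives a 2,5-dihydrofuran whose doubly activated C2–H allows late dehydrogenation to the furan. The precursor is the ether between racemic 1-[2,5-bis(silyloxy)phenyl]prop-2-en-1-ol and an enantioenriched 2-(bromomethyl)allyl isovalerate, whose stereocentre comes from a Brown allylation and is never touched afterwards.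

Key step: step 11

Assumption: the aryl carbinol carbon of 5, 18 and 19 is carried as a mixture of epimers because it becomes sp2 in step 12. Ring atoms are numbered as in the final furan throughout (O1, C2 aryl, C3 H, C4 side chain, C5 H).

**Route**

Step 1
Reactants: 1 2,5-dihydroxybenzaldehyde
Product: 2 2,5-bis(tert-butyldimethylsilyloxy)benzaldehyde
Conditions: TBSCl (2.4 equiv), imidazole (5 equiv), DMF, rt
Reagents that add atoms: tert-butyldimethylsilyl chloride, CC(C)(C)[Si](C)(C)Cl
Why: Imidazole-promoted silyl ether formation in DMF should cap both phenols, including the hydrogen-bonded ortho hydroxyl, while the aldehyde is inert.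

Step 2
Reactants: 2 2,5-bis(tert-butyldimethylsilyloxy)benzaldehyde; 3 vinylmagnesium bromide
Product: 5 1-[2,5-bis(tert-butyldimethylsilyloxy)phenyl]prop-2-en-1-ol (racemic), via bromomagnesium alkoxide 4 (not isolated)
Conditions: THF, −78 °C; then sat. aq. NH4Cl at −78 °C
Reagents that add atoms: none
Why: Grignard 1,2-addition to the aryl aldehyde gives the secondary allylic benzylic alcohol as a racemate, which is acceptable because this carbon becomes sp2 in step 12, and cold addition with a cold quench should keep the ortho silyl group from migrating to the alkoxide.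

Step 3
Reactants: 6 2-methylenepropane-1,3-diol
Product: 7 2-{[(tert-butyldimethylsilyl)oxy]methyl}prop-2-en-1-ol
Conditions: TBSCl (1.0 equiv), imidazole (1.5 equiv), 6 (3 equiv), DMF, 0 °C
Reagents that add atoms: tert-butyldimethylsilyl chloride, CC(C)(C)[Si](C)(C)Cl
Why: Statistical monosilylation of a symmetrical diol, in which the cheap water-soluble diol is used in excess so that the limiting silyl chloride ends up mainly as the mono ether and the surplus diol is washed out.

Step 4
Reactants: 7 2-{[(tert-butyldimethylsilyl)oxy]methyl}prop-2-en-1-ol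
Product: 8 2-{[(tert-butyldimethylsilyl)oxy]methyl}prop-2-enal
Conditions: activated MnO2 (10 equiv), CH2Cl2, rt
Reagents that add atoms: none
Why: Activated MnO2 oxidises allylic alcohols selectively to enals under neutral heterogeneous conditions that leave the silyl ether untouched.

Step 5
Reactants: 8 2-{[(tert-butyldimethylsilyl)oxy]methyl}prop-2-enal; 9 (+)-B-allyldiisopinocampheylborane (reagent derived from (−)-α-pinene, commercial pentane solution)
Product: 11 (3R)-2-{[(tert-butyldimethylsilyl)oxy]methyl}hexa-1,5-dien-3-ol, via diisopinocampheylborinate ester 10 (not isolated)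
Conditions: Et2O, −78 °C; then 3 M NaOH, 30% H2O2, 0 °C to rt
Reagents that add atoms: none
Why: Brown allylboration through a chair-like six-membered transition state, in which the isopinocampheyl groups of this reagent antipode direct the allyl group to the Re face of the aldehyde and so set the (R) carbinol centre, after which alkaline peroxide cleaves the borinate.

Step 6
Reactants: 11 (3R)-2-{[(tert-butyldimethylsilyl)oxy]methyl}hexa-1,5-dien-3-ol; 12 2-methyl-2-butene
Product: 13 (3R)-2-{[(tert-butyldimethylsilyl)oxy]methyl}-6-methylhepta-1,5-dien-3-ol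
Conditions: second-generation Grubbs catalyst RuCl2(=CHPh)(H2IMes)(PCy3) (3 mol%), 12/CH2Cl2 1:1, 35 °C, sealed vessel
Reagents that add atoms: none
Why: Olefin cross-metathesis of the monosubstituted terminal alkene with excess 2-methyl-2-butene installs the isopropylidene terminus with loss of propene, while the hindered 1,1-disubstituted alkene stays out of the reaction and the stereocentre is not involved.

Step 7
Reactants: 13 (3R)-2-{[(tert-butyldimethylsilyl)oxy]methyl}-6-methylhepta-1,5-dien-3-ol; 14 3-methylbutanoyl chloride
Product: 15 (3R)-2-{[(tert-butyldimethylsilyl)oxy]methyl}-6-methylhepta-1,5-dien-3-yl 3-methylbutanoate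
Conditions: pyridine (3 equiv), DMAP (0.1 equiv), CH2Cl2, 0 °C to rt
Reagents that add atoms: none
Why: DMAP-catalysed acylation through the acylpyridinium ion esterifies the secondary allylic alcohol with retention, since only the O–H bond is broken.

Step 8
Reactants: 15 (3R)-2-{[(tert-butyldimethylsilyl)oxy]methyl}-6-methylhepta-1,5-dien-3-yl 3-methylbutanoate
Product: 16 (3R)-2-(hydroxymethyl)-6-methylhepta-1,5-dien-3-yl 3-methylbutanoate
Conditions: HF·pyridine, pyridine, THF, 0 °C
Reagents that add atoms: none
Why: Buffered HF·pyridine cleaves the primary alkyl silyl ether by Si–F bond formation under weakly acidic conditions, which avoids the alkoxide that would trigger 1,3-acyl migration from the neighbouring ester.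

Step 9
Reactants: 16 (3R)-2-(hydroxymethyl)-6-methylhepta-1,5-dien-3-yl 3-methylbutanoate
Product: 17 (3R)-2-(bromomethyl)-6-methylhepta-1,5-dien-3-yl 3-methylbutanoate
Conditions: CBr4 (1.3 equiv), PPh3 (1.3 equiv), CH2Cl2, 0 °C
Reagents that add atoms: carbon tetrabromide, BrC(Br)(Br)Br
Why: Appel reaction, in which bromide displaces the alkoxyphosphonium group at the primary allylic carbon (direct and allylically transposed attack give the same constitution) under neutral conditions that spare the ester and the stereocentre.

Step 10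
Reactants: 5 1-[2,5-bis(tert-butyldimethylsilyloxy)phenyl]prop-2-en-1-ol (1.5 equiv); 17 (3R)-2-(bromomethyl)-6-methylhepta-1,5-dien-3-yl 3-methylbutanoate
Product: 18 (3R)-2-({1-[2,5-bis(tert-butyldimethylsilyloxy)phenyl]prop-2-en-1-yl}oxymethyl)-6-methylhepta-1,5-dien-3-yl 3-methylbutanoate (two epimers at the aryl carbinol carbon)
Conditions: Ag2O (2 equiv), Bu4NI (0.1 equiv), 4 Å MS, CH2Cl2, rt, dark
Reagents that add atoms: none
Why: Silver oxide-mediated O-alkylation (Purdie-type Williamson etherification) with the reactive 2-substituted allylic bromide proceeds without a free alkoxide, so neither the isovalerate nor the ortho silyl group is attacked, and the (R) centre is not touched.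

Step 11
Reactants: 18 (3R)-2-({1-[2,5-bis(tert-butyldimethylsilyloxy)phenyl]prop-2-en-1-yl}oxymethyl)-6-methylhepta-1,5-dien-3-yl 3-methylbutanoate
Product: 19 (1R)-1-{5-[2,5-bis(tert-butyldimethylsilyloxy)phenyl]-2,5-dihydrofuran-3-yl}-4-methylpent-3-en-1-yl 3-methylbutanoate (two epimers at the aryl-bearing ring carbon)
Conditions: second-generation Grubbs catalyst RuCl2(=CHPh)(H2IMes)(PCy3) (5 mol%), CH2Cl2 (0.005 M), 40 °C, argon sparge
Reagents that add atoms: none
Why: The ruthenium benzylidene first exchanges onto the unhindered vinyl group of 18; the new alkylidene adds across the tethered 1,1-disubstituted alkene to a ruthenacyclobutane, which cycloreverts to the ring C3=C4 double bond and a ruthenium methylidene that re-enters the cycle at the next vinyl group with release of ethylene. The closest known reaction type is ring-closing olefin metathesis of allyl 2-substituted-allyl ethers to 3-substituted 2,5-dihydrofurans. The single ring formed, the oxygen-containing five-membered ring, closes by carbon–carbon double-bond formation between the former vinyl CH (C3) and the substituted alkene carbon (C4), the ether oxygen being already in the tether. No stereocentre is created, the (R)-acyloxy centre lies outside the reacting atoms and is left intact by the neutral catalyst, and the epimeric aryl-bearing carbon is carried through unchanged. Three alkenes compete for the catalyst, but the trisubstituted prenyl alkene is a poor metathesis partner and could only close an eight-membered ring, whereas the 1,1-disubstituted alkene closes a strain-free five-membered ring. High dilution and removal of ethylene suppress dimerisation through the vinyl group.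

Step 12
Reactants: 19 (1R)-1-{5-[2,5-bis(tert-butyldimethylsilyloxy)phenyl]-2,5-dihydrofuran-3-yl}-4-methylpent-3-en-1-yl 3-methylbutanoate
Product: 20 (1R)-1-{5-[2,5-bis(tert-butyldimethylsilyloxy)phenyl]furan-3-yl}-4-methylpent-3-en-1-yl 3-methylbutanoate
Conditions: DDQ (1.2 equiv), dry toluene, rt
Reagents that add atoms: none
Why: Quinone dehydrogenation of a 2,5-dihydrofuran, in which DDQ removes hydride from ring C2 (activated at once by the aryl group, the ring alkene and the ring oxygen) and the resulting oxocarbenium ion loses the C5 proton, so both epimers converge on the aromatic furan.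

Step 13
Reactants: 20 (1R)-1-{5-[2,5-bis(tert-butyldimethylsilyloxy)phenyl]furan-3-yl}-4-methylpent-3-en-1-yl 3-methylbutanoate
Product: 21 (1R)-1-[5-(2,5-dihydroxyphenyl)furan-3-yl]-4-methylpent-3-en-1-yl 3-methylbutanoate
Conditions: TBAF (2.4 equiv), AcOH (2.6 equiv), THF, 0 °C, argon
Reagents that add atoms: none
Why: Fluoride cleaves both aryl silyl ethers by Si–O to Si–F exchange, and acetic acid buffering prevents phenoxide formation so that the isovalerate neither migrates nor hydrolyses and the hydroquinone is not oxidised by air.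

**Compound list**

1 | 2,5-dihydroxybenzaldehyde | O=Cc1cc(O)ccc1O | starting material
2 | 2,5-bis(tert-butyldimethylsilyloxy)benzaldehyde | O=Cc1cc(O[Si](C)(C)C(C)(C)C)ccc1O[Si](C)(C)C(C)(C)C | intermediate
3 | vinylmagnesium bromide | C=C[Mg]Br | starting material
4 | bromomagnesium alkoxide of 5 | C=CC(O[Mg]Br)c1cc(O[Si](C)(C)C(C)(C)C)ccc1O[Si](C)(C)C(C)(C)C | intermediate (not isolated)
5 | 1-[2,5-bis(tert-butyldimethylsilyloxy)phenyl]prop-2-en-1-ol, racemic | C=CC(O)c1cc(O[Si](C)(C)C(C)(C)C)ccc1O[Si](C)(C)C(C)(C)C | intermediate
6 | 2-methylenepropane-1,3-diol | C=C(CO)CO | starting material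
7 | 2-{[(tert-butyldimethylsilyl)oxy]methyl}prop-2-en-1-ol | C=C(CO)CO[Si](C)(C)C(C)(C)C | intermediate
8 | 2-{[(tert-butyldimethylsilyl)oxy]methyl}prop-2-enal | C=C(C=O)CO[Si](C)(C)C(C)(C)C | intermediate
9 | (+)-B-allyldiisopinocampheylborane | C=CCB([C@H]1C[C@H]2C[C@@H]([C@@H]1C)C2(C)C)[C@H]1C[C@H]2C[C@@H]([C@@H]1C)C2(C)C | starting material
10 | diisopinocampheylborinate ester of 11 | C=CC[C@@H](OB([C@H]1C[C@H]2C[C@@H]([C@@H]1C)C2(C)C)[C@H]1C[C@H]2C[C@@H]([C@@H]1C)C2(C)C)C(=C)CO[Si](C)(C)C(C)(C)C | intermediate (not isolated)
11 | (3R)-2-{[(tert-butyldimethylsilyl)oxy]methyl}hexa-1,5-dien-3-ol | C=CC[C@@H](O)C(=C)CO[Si](C)(C)C(C)(C)C | intermediate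
12 | 2-methyl-2-butene | CC=C(C)C | starting material
13 | (3R)-2-{[(tert-butyldimethylsilyl)oxy]methyl}-6-methylhepta-1,5-dien-3-ol | CC(C)=CC[C@@H](O)C(=C)CO[Si](C)(C)C(C)(C)C | intermediate
14 | 3-methylbutanoyl chloride | CC(C)CC(=O)Cl | starting material
15 | (3R)-2-{[(tert-butyldimethylsilyl)oxy]methyl}-6-methylhepta-1,5-dien-3-yl 3-methylbutanoate | CC(C)=CC[C@@H](OC(=O)CC(C)C)C(=C)CO[Si](C)(C)C(C)(C)C | intermediate
16 | (3R)-2-(hydroxymethyl)-6-methylhepta-1,5-dien-3-yl 3-methylbutanoate | CC(C)=CC[C@@H](OC(=O)CC(C)C)C(=C)CO | intermediate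
17 | (3R)-2-(bromomethyl)-6-methylhepta-1,5-dien-3-yl 3-methylbutanoate | CC(C)=CC[C@@H](OC(=O)CC(C)C)C(=C)CBr | intermediate
18 | (3R)-2-({1-[2,5-bis(tert-butyldimethylsilyloxy)phenyl]prop-2-en-1-yl}oxymethyl)-6-methylhepta-1,5-dien-3-yl 3-methylbutanoate, two epimers at the aryl carbinol carbon | C=CC(OCC(=C)[C@H](OC(=O)CC(C)C)CC=C(C)C)c1cc(O[Si](C)(C)C(C)(C)C)ccc1O[Si](C)(C)C(C)(C)C | intermediate
19 | (1R)-1-{5-[2,5-bis(tert-butyldimethylsilyloxy)phenyl]-2,5-dihydrofuran-3-yl}-4-methylpent-3-en-1-yl 3-methylbutanoate, two epimers at the aryl-bearing ring carbon | CC(C)=CC[C@@H](OC(=O)CC(C)C)C1=CC(c2cc(O[Si](C)(C)C(C)(C)C)ccc2O[Si](C)(C)C(C)(C)C)OC1 | intermediate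
20 | (1R)-1-{5-[2,5-bis(tert-butyldimethylsilyloxy)phenyl]furan-3-yl}-4-methylpent-3-en-1-yl 3-methylbutanoate | CC(C)=CC[C@@H](OC(=O)CC(C)C)c1coc(-c2cc(O[Si](C)(C)C(C)(C)C)ccc2O[Si](C)(C)C(C)(C)C)c1 | intermediate
21 | (1R)-1-[5-(2,5-dihydroxyphenyl)furan-3-yl]-4-methylpent-3-en-1-yl 3-methylbutanoate | CC(C)=CC[C@@H](OC(=O)CC(C)C)c1coc(-c2cc(O)ccc2O)c1 | target

**Totals**

Total step count: 13.
Longest linear sequence: 11 steps (6 to 21, steps 3 to 13); the aryl branch (steps 1 and 2) joins at step 10.

**Steps most likely to fail**

1. Step 11 (ring-closing metathesis). Closure onto the hindered, acyloxy-flanked 1,1-disubstituted alkene may be slower than intermolecular metathesis through the vinyl group or ruthenium hydride-induced migration of the allyl ether double bonds, so that oligomerisation and enol ether formation take over. The fallback takes the furan ring from a commercial aldehyde and attaches the aryl group by cross-coupling; it sets out from 9 (reusing 12 and 14) and comes back at 20, so that step 12 is not needed either.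
   - 3-Furaldehyde F3 would be allylated with 9 (Et2O, −78 °C; then NaOH, H2O2) through the borinate F4 (not isolated) to (R)-1-(furan-3-yl)but-3-en-1-ol F5, with the same Re-face addition as in step 5.
   - Cross-metathesis with 12 under the conditions of step 6 would give (R)-1-(furan-3-yl)-4-methylpent-3-en-1-ol F6.
   - Acylation with 14 (pyridine, DMAP) would give the isovalerate F7.
   - Iridium-catalysed C–H borylation ([Ir(OMe)(cod)]2, 4,4′-di-tert-butyl-2,2′-bipyridine, B2pin2, hexane, rt) should take place at the α-position remote from the side chain and give the pinacol boronate F8.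
   - Bromohydroquinone F9 would be silylated (TBSCl, imidazole, DMF) to 2-bromo-1,4-bis(tert-butyldimethylsilyloxy)benzene F10.
   - Suzuki–Miyaura coupling of F8 with F10 (Pd(OAc)2, SPhos, K3PO4, THF/H2O, 40 °C) would give 20.

2. Step 10 (etherification). O-Alkylation of the hindered secondary alcohol on the silver oxide surface may be slow, so that silver-assisted ionisation of the bromide with participation of the neighbouring isovalerate (acyl shift) or self-condensation of 5 competes. The fallback replaces the silver-assisted alkylation by palladium π-allyl chemistry; it sets out from 16 and 5 and comes back at 18.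
   - 16 would be treated with methyl chloroformate and pyridine (CH2Cl2, 0 °C) to give the allylic methyl carbonate F1.
   - 5 would be converted with Et2Zn (0.5 equiv, THF) into its zinc bis-alkoxide F2 (not isolated).
   - F2 would be combined with F1, Pd(OAc)2 (5 mol%) and 2-(di-tert-butylphosphino)biphenyl at rt. Ionisation of the carbonate by zerovalent palladium gives a 2-substituted π-allyl complex whose two CH2 termini are equivalent, so attack of the zinc alkoxide at either end leads to 18 (palladium-catalysed allylic etherification). The carbonate should ionise much faster than the hindered secondary isovalerate.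

3. Step 12 (dehydrogenation). The quinone may oxidise the electron-rich bis(silyloxy)arene or the newly formed aryl furan further, or abstract hydride at the prenyl allylic positions, so that over-oxidation competes with aromatisation. The fallback builds the furan oxidation level into the metathesis substrate, so that aromatisation is a loss of methanol and no oxidant meets the arene; it sets out from 16 and 5 and comes back at 20.
   - 16 would be oxidised with activated MnO2 (CH2Cl2, rt) to the enal F11.
   - F11 would be converted with HC(OMe)3 and PPTS in MeOH into the dimethyl acetal F12.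
   - F12 would be transacetalised with 5 (PPTS, toluene, 50 °C, methanol removed under reduced pressure) to the mixed acetal F13.
   - Ring-closing metathesis under the conditions of step 11 would give the 5-methoxy-2,5-dihydrofuran F14.
   - PPTS in CH2Cl2 would eliminate methanol from F14 by ionisation at the acetal carbon and loss of the C2 proton, giving 20.

**Further compounds**

F1 | step 10 | (3R)-2-{[(methoxycarbonyl)oxy]methyl}-6-methylhepta-1,5-dien-3-yl 3-methylbutanoate | CC(C)=CC[C@@H](OC(=O)CC(C)C)C(=C)COC(=O)OC
F2 | step 10 | zinc bis-alkoxide of 5 (not isolated) | C=CC(O[Zn]OC(C=C)c1cc(O[Si](C)(C)C(C)(C)C)ccc1O[Si](C)(C)C(C)(C)C)c1cc(O[Si](C)(C)C(C)(C)C)ccc1O[Si](C)(C)C(C)(C)C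
F3 | step 11 | 3-furaldehyde (commercial input) | O=Cc1ccoc1
F4 | step 11 | diisopinocampheylborinate ester of F5 (not isolated) | C=CC[C@@H](OB([C@H]1C[C@H]2C[C@@H]([C@@H]1C)C2(C)C)[C@H]1C[C@H]2C[C@@H]([C@@H]1C)C2(C)C)c1ccoc1
F5 | step 11 | (1R)-1-(furan-3-yl)but-3-en-1-ol | C=CC[C@@H](O)c1ccoc1
F6 | step 11 | (1R)-1-(furan-3-yl)-4-methylpent-3-en-1-ol | CC(C)=CC[C@@H](O)c1ccoc1
F7 | step 11 | (1R)-1-(furan-3-yl)-4-methylpent-3-en-1-yl 3-methylbutanoate | CC(C)=CC[C@@H](OC(=O)CC(C)C)c1ccoc1
F8 | step 11 | (1R)-4-methyl-1-[5-(4,4,5,5-tetramethyl-1,3,2-dioxaborolan-2-yl)furan-3-yl]pent-3-en-1-yl 3-methylbutanoate | CC(C)=CC[C@@H](OC(=O)CC(C)C)c1coc(B2OC(C)(C)C(C)(C)O2)c1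
F9 | step 11 | bromohydroquinone (commercial input) | Oc1ccc(O)c(Br)c1
F10 | step 11 | 2-bromo-1,4-bis(tert-butyldimethylsilyloxy)benzene | Brc1cc(O[Si](C)(C)C(C)(C)C)ccc1O[Si](C)(C)C(C)(C)C
F11 | step 12 | (3R)-2-formyl-6-methylhepta-1,5-dien-3-yl 3-methylbutanoate | CC(C)=CC[C@@H](OC(=O)CC(C)C)C(=C)C=O
F12 | step 12 | (3R)-2-(dimethoxymethyl)-6-methylhepta-1,5-dien-3-yl 3-methylbutanoate | CC(C)=CC[C@@H](OC(=O)CC(C)C)C(=C)C(OC)OC
F13 | step 12 | (3R)-2-[({1-[2,5-bis(tert-butyldimethylsilyloxy)phenyl]prop-2-en-1-yl}oxy)(methoxy)methyl]-6-methylhepta-1,5-dien-3-yl 3-methylbutanoate, mixture of diastereomers | C=CC(OC(OC)C(=C)[C@H](OC(=O)CC(C)C)CC=C(C)C)c1cc(O[Si](C)(C)C(C)(C)C)ccc1O[Si](C)(C)C(C)(C)C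
F14 | step 12 | (1R)-1-{5-[2,5-bis(tert-butyldimethylsilyloxy)phenyl]-2-methoxy-2,5-dihydrofuran-3-yl}-4-methylpent-3-en-1-yl 3-methylbutanoate, mixture of diastereomers | CC(C)=CC[C@@H](OC(=O)CC(C)C)C1=CC(c2cc(O[Si](C)(C)C(C)(C)C)ccc2O[Si](C)(C)C(C)(C)C)OC1OC
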